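**Plan**

- Numbering, kept for every intermediate: C1(OAc)–C2–C3(Me)–C4(OH)–C5(=O)–C6(=CMe2)–C7–C8=C9(Me)–C10(OAc), with C10 bonded to C1 and C2–C7 as fusion bond; ring A = C1, C2, C7, C8, C9, C10; ring B = C2 to C7.
- Retrosynthesis: the C4-OH/C5=O pair goes back to a C4 ketone (ketol shift, C5 hydroxylation) and the acetates to silyl ethers; the only skeletal cut is C6–C7 with C4–C9 re-joined, which leads to a 2-allenylbicyclo[2.2.2]oct-5-en-2-ol; then C4–C5 (allenyl anion plus ketone), the C1/C10 oxygens, and the Diels–Alder bonds C1–C2 and C9–C10 to dearomatised 2,6-dimethylphenol.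
- Enabling feature: ring B is cis-fused, has the exocyclic C6=CMe2 next to C7 and a carbonyl-level C4 two atoms further on, and ring A has its alkene at C8=C9 directly beside C7. This is the pattern left when a C4 allenyl carbinol shifts [3,3] across a C7=C8 bridge while C4–C9 breaks.
- Forward: the bicyclo[2.2.2]octadienone is built first, the ring-A diol is installed on the rigid bicycle, the allene is added at C4, and the oxy-Cope step then opens the bicycle. Ring A is inherited (C2, C9 and the C1–C10 and C7–C8 bridges), ring B is closed, and the ring-B oxidation pattern is set last.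
- Stereochemistry: the absolute configuration comes from the resolved C3 centre of the bicyclic acetate. It is relayed to C1/C10 (hydroxyl-directed osmylation), to the C4 carbinol (face-selective addition) and to C2/C7 (suprafacial shift, cis fusion). C3 (equilibration) and C4 (axial protonation) are the thermodynamically favoured epimers.

Key step: step 9

Remark: the elution order of the enantiomers of 6 cannot be predicted, so it is assumed that the (3S) antipode 7 is identified by an independent assignment (crystal structure of a heavy-atom derivative) before it is carried on.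

**Step 1**
Reactants: 1 2,6-dimethylphenol
Product: 3 rac-6-acetoxy-2,6-dimethylcyclohexa-2,4-dien-1-one, via aryloxylead triacetate 2 (not isolated)
Conditions: Pb(OAc)4 (1.1 equiv), AcOH, rt
Reagents that add atoms: lead tetraacetate, CC(=O)O[Pb](OC(C)=O)(OC(C)=O)OC(C)=O
Why: Wessely oxidation, in which ligand exchange binds the phenol to lead and an acetate is delivered to a methyl-bearing ortho carbon (both ortho positions are equivalent); the quaternary centre (later C3) forms as a racemate, and the 2,6-disubstituted dienone should be slow to dimerise.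

**Step 2**
Reactants: 3 rac-6-acetoxy-2,6-dimethylcyclohexa-2,4-dien-1-one; 4 phenyl vinyl sulfoxide
Product: 6 rac-3-acetoxy-1,3-dimethylbicyclo[2.2.2]octa-5,7-dien-2-one, via sulfoxide cycloadduct 5 (not isolated)
Conditions: 4 (3 equiv), PhMe, 110 °C, sealed tube, dark
Reagents that add atoms: none
Why: Diels–Alder reaction with the vinyl sulfoxide as an ethyne equivalent, followed in the same pot by thermal syn-elimination of benzenesulfenic acid; every regio- and stereoisomer of the adduct should converge on one racemic dienone, because the two etheno bridges are constitutionally equal and C3 is its only independent stereocentre.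

**Step 3**
Reactants: 6 rac-3-acetoxy-1,3-dimethylbicyclo[2.2.2]octa-5,7-dien-2-one
Product: 7 (3S)-3-acetoxy-1,3-dimethylbicyclo[2.2.2]octa-5,7-dien-2-one
Conditions: preparative HPLC, amylose tris(3,5-dimethylphenylcarbamate) phase, hexane/i-PrOH
Reagents that add atoms: none
Why: Chromatographic resolution of a rigid, configurationally fixed ketone on a polysaccharide carbamate phase; no stereocentre is formed, and the antipode that places the C3 oxygen beside the later C1–C10 bridge is kept.

**Step 4**
Reactants: 7 (3S)-3-acetoxy-1,3-dimethylbicyclo[2.2.2]octa-5,7-dien-2-one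
Product: 8 (3S)-3-hydroxy-1,3-dimethylbicyclo[2.2.2]octa-5,7-dien-2-one
Conditions: K2CO3 (0.2 equiv), MeOH, 0 °C
Reagents that add atoms: none
Why: Base-catalysed transesterification of an activated α-keto acetate; the ketone has no α-hydrogen and the quaternary C3 cannot epimerise, and the low temperature should keep the α-ketol from rearranging.

**Step 5**
Reactants: 8 (3S)-3-hydroxy-1,3-dimethylbicyclo[2.2.2]octa-5,7-dien-2-one
Product: 10 3,7,8-trihydroxy-1,3-dimethylbicyclo[2.2.2]oct-5-en-2-one (C1 and C10 hydroxyls cis on the side facing the C3–C4 bridge), via osmate ester 9 (not isolated)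
Conditions: OsO4 (1.05 equiv), TMEDA (1.1 equiv), CH2Cl2, −78 °C; then aq. Na2SO3, THF, 50 °C
Reagents that add atoms: osmium tetroxide, O=[Os](=O)(=O)=O
Why: Hydroxyl-directed dihydroxylation, in which the OsO4–TMEDA complex accepts a hydrogen bond from the C3 hydroxyl, a homoallylic donor held rigidly beside the C1=C10 bridge on the side of the ketone bridge; this should select both the alkene and its face, setting C1 and C10 cis with both oxygens turned toward the C3–C4 bridge.

**Step 6**
Reactants: 10 3,7,8-trihydroxy-1,3-dimethylbicyclo[2.2.2]oct-5-en-2-one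
Product: 11 3-hydroxy-1,3-dimethyl-7,8-bis(triethylsilyloxy)bicyclo[2.2.2]oct-5-en-2-one
Conditions: Et3SiCl (2.5 equiv), imidazole, DMF, 0 °C → rt
Reagents that add atoms: chlorotriethylsilane, CC[Si](Cl)(CC)CC
Why: Silylation with a chlorosilane and imidazole should take the two secondary hydroxyls and leave the hindered tertiary α-keto hydroxyl free, which is removed in the next step.

**Step 7**
Reactants: 11 3-hydroxy-1,3-dimethyl-7,8-bis(triethylsilyloxy)bicyclo[2.2.2]oct-5-en-2-one
Product: 14 1,3-dimethyl-7,8-bis(triethylsilyloxy)bicyclo[2.2.2]oct-5-en-2-one (C3 methyl toward the C7=C8 alkene), via samarium enolate 12 (not isolated), via C3-epimeric ketone 13 (not isolated)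
Conditions: SmI2 (3 equiv), THF/MeOH, −78 → 0 °C; then NaOMe (0.3 equiv) in MeOH, 0 °C → rt
Reagents that add atoms: none
Why: Reductive cleavage of an α-hydroxy ketone by SmI2 through ketyl and enolate; protonation from the open alkene side would push the methyl against the C1 silyloxy group, so methoxide equilibration through the enolate should move the C3 methyl to the side of the C7=C8 alkene (thermodynamic control; the ketone has no other acidic position).

**Step 8**
Reactants: 14 1,3-dimethyl-7,8-bis(triethylsilyloxy)bicyclo[2.2.2]oct-5-en-2-one; 15 3-methylbuta-1,2-diene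
Product: 17 1,3-dimethyl-2-(3-methylbuta-1,2-dien-1-yl)-7,8-bis(triethylsilyloxy)bicyclo[2.2.2]oct-5-en-2-ol (allene over the C7=C8 alkene), via allenyllithium 16 (not isolated)
Conditions: 15 (2.2 equiv), n-BuLi (2 equiv), THF, −78 → −40 °C; then 14, −78 → −20 °C; aq. NH4Cl
Reagents that add atoms: none
Why: 1,2-Addition of a γ,γ-disubstituted allenyllithium, which reacts at its unsubstituted terminus to give the allenyl carbinol; it should approach C4 from the side of the C7=C8 alkene because the opposite face lies under the C10 silyloxy group (a 1,3-syn substituent), which sets C4 with the allene over the alkene and the hydroxyl toward the silyloxy bridge.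

**Step 9**
Reactants: 17 1,3-dimethyl-2-(3-methylbuta-1,2-dien-1-yl)-7,8-bis(triethylsilyloxy)bicyclo[2.2.2]oct-5-en-2-ol
Product: 20 cis-fused decalin ketone (1R,2S,3R,7R,10S in the route numbering; C4 ketone; C5 methylene; C6 isopropylidene; C8=C9; 1,10-bis(triethylsilyloxy)), via potassium alkoxide 18 (not isolated), via potassium dienolate 19 (not isolated)
Conditions: KH (1.5 equiv), 18-crown-6 (1.5 equiv), THF, 0 °C → rt; then AcOH in THF, −78 °C
Reagents that add atoms: none
Why: Deprotonation gives alkoxide 18, whose C4–C9 bond is weakened, and a concerted suprafacial [3,3] shift through the boat-like array C6=C5–C4–C9–C8=C7 forms C6–C7 as C4–C9 breaks, driven by loss of bicyclic strain and formation of the conjugated dienolate 19. The closest known reaction type is the anionic oxy-Cope rearrangement of 2-vinylbicyclo[2.2.2]oct-5-en-2-ols to cis-decalinones, here with an allene in place of the vinyl group, so that C6 keeps its exocyclic double bond to CMe2. Ring B (C2 to C7) closes as a six-membered ring in a sigmatropic mode, while ring A is what remains of the bicycle (C2 and C9 with the C1–C10 and C7–C8 bridges, the alkene moving to C8=C9). The one new stereocentre, C7, is controlled by the C2 bridgehead, because the allene can reach C7 only on the alkene face turned toward the carbinol bridge, which puts H7 cis to H2. The step needs the allene syn to the only alkene, secured by the facial selectivity of step 8, and kinetic protonation of 19 at C5, secured by the cold acetic acid quench, so that the isopropylidene stays out of conjugation until step 13. C1, C3 and C10 are not touched.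

**Step 10**
Reactants: 20 cis-fused decalin ketone with 1,10-bis(triethylsilyloxy) groups
Product: 21 1,10-dihydroxy decalin ketone (1R,2S,3R,7R,10S)
Conditions: HF·pyridine, pyridine, THF, 0 °C → rt
Reagents that add atoms: none
Why: Fluoride-mediated cleavage of the two secondary silyl ethers in a pyridine-buffered medium that should neither enolise the β,γ-unsaturated ketone nor touch the C3 centre.

**Step 11**
Reactants: 21 1,10-dihydroxy decalin ketone
Product: 22 1,10-diacetoxy decalin ketone (1R,2S,3R,7R,10S)
Conditions: Ac2O, pyridine, DMAP (cat.), CH2Cl2, 0 °C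
Reagents that add atoms: acetic anhydride, CC(=O)OC(C)=O
Why: Nucleophile-catalysed acylation of the only two hydroxyls present; putting the acetates on before any ring-B hydroxyl exists avoids a later need to tell three secondary alcohols apart.

**Step 12**
Reactants: 22 1,10-diacetoxy decalin ketone
Product: 24 5-hydroxy-4-ketone diacetate (C5 epimers), via potassium dienolate 23 (not isolated)
Conditions: KN(SiMe3)2 (1.1 equiv), THF, −78 °C; 2-(phenylsulfonyl)-3-phenyloxaziridine (1.3 equiv), −78 °C; AcOH, −78 °C
Reagents that add atoms: 2-(phenylsulfonyl)-3-phenyloxaziridine, O=S(=O)(c1ccccc1)N1OC1c1ccccc1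
Why: Enolate hydroxylation with an N-sulfonyloxaziridine; the amide base should remove the C5 proton, which is α to the ketone and allylic and so far more acidic than C3–H or the acetate protons, and the extended enolate is oxidised at its α-carbon; the C5 configuration is of no consequence because it is erased in step 13.

**Step 13**
Reactants: 24 5-hydroxy-4-ketone diacetate
Product: 26 target CNP0333818.1 (1R,2S,3R,4S,7R,10S in the route numbering), via enediol 25 (not isolated)
Conditions: DBU (0.2 equiv), CH2Cl2, 0 °C
Reagents that add atoms: none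
Why: α-Ketol transposition of the Lobry de Bruyn–Alberda van Ekenstein type through enediol 25, driven by conjugation of the new C5 carbonyl with the isopropylidene; C4 should be protonated axially from the convex face, giving the equatorial hydroxyl trans to the C3 methyl, which is also the more stable epimer, and the product lacks the doubly activated C–H of 24 and so should not react further under the catalytic base.

**Compound list**

1 | 2,6-dimethylphenol | Cc1cccc(C)c1O | starting material
2 | (2,6-dimethylphenoxy)lead triacetate | Cc1cccc(C)c1O[Pb](OC(C)=O)(OC(C)=O)OC(C)=O | intermediate (not isolated)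
3 | rac-6-acetoxy-2,6-dimethylcyclohexa-2,4-dien-1-one (racemate) | CC(=O)OC1(C)C=CC=C(C)C1=O | intermediate
4 | phenyl vinyl sulfoxide (racemic at sulfur) | C=CS(=O)c1ccccc1 | starting material
5 | 3-acetoxy-1,3-dimethyl-7-(phenylsulfinyl)bicyclo[2.2.2]oct-5-en-2-one, mixture of regio- and stereoisomers, one constitution drawn | CC(=O)OC1(C)C(=O)C2(C)C=CC1CC2S(=O)c1ccccc1 | intermediate (not isolated)
6 | rac-3-acetoxy-1,3-dimethylbicyclo[2.2.2]octa-5,7-dien-2-one (racemate) | CC(=O)OC1(C)C(=O)C2(C)C=CC1C=C2 | intermediate
7 | (3S)-3-acetoxy-1,3-dimethylbicyclo[2.2.2]octa-5,7-dien-2-one | CC(=O)O[C@]1(C)C(=O)[C@@]2(C)C=C[C@@H]1C=C2 | intermediate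
8 | (3S)-3-hydroxy-1,3-dimethylbicyclo[2.2.2]octa-5,7-dien-2-one | O[C@]1(C)C(=O)[C@@]2(C)C=C[C@@H]1C=C2 | intermediate
9 | cyclic osmate ester OsO2(OR)2(TMEDA) of 10 at the C1 and C10 oxygens (hexavalent osmium) | O[C@]1(C)C(=O)[C@@]2(C)C=C[C@@H]1[C@H]3O[Os-2]4(=O)(=O)([N+](C)(C)CC[N+]4(C)C)O[C@@H]23 | intermediate (not isolated)
10 | (3S)-3,7,8-trihydroxy-1,3-dimethylbicyclo[2.2.2]oct-5-en-2-one; the 7- and 8-hydroxyls (C10 and C1) are cis and face the ketone bridge, on the same side as the 3-hydroxyl | O[C@]1(C)C(=O)[C@@]2(C)C=C[C@@H]1[C@@H](O)[C@H]2O | intermediate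
11 | 3-hydroxy-1,3-dimethyl-7,8-bis(triethylsilyloxy)bicyclo[2.2.2]oct-5-en-2-one, configuration as in 10 | O[C@]1(C)C(=O)[C@@]2(C)C=C[C@@H]1[C@@H](O[Si](CC)(CC)CC)[C@H]2O[Si](CC)(CC)CC | intermediate
12 | samarium enolate (C3=C4, O–SmI2; trivalent samarium) of the bis(silyloxy) ketone | CC1=C(O[Sm](I)I)[C@@]2(C)C=C[C@@H]1[C@@H](O[Si](CC)(CC)CC)[C@H]2O[Si](CC)(CC)CC | intermediate (not isolated)
13 | 1,3-dimethyl-7,8-bis(triethylsilyloxy)bicyclo[2.2.2]oct-5-en-2-one, C3 methyl on the side of the silyloxy bridge | C[C@@H]1C(=O)[C@@]2(C)C=C[C@@H]1[C@@H](O[Si](CC)(CC)CC)[C@H]2O[Si](CC)(CC)CC | intermediate (not isolated)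
14 | 1,3-dimethyl-7,8-bis(triethylsilyloxy)bicyclo[2.2.2]oct-5-en-2-one, C3 methyl on the side of the C7=C8 alkene | C[C@H]1C(=O)[C@@]2(C)C=C[C@@H]1[C@@H](O[Si](CC)(CC)CC)[C@H]2O[Si](CC)(CC)CC | intermediate
15 | 3-methylbuta-1,2-diene | CC(C)=C=C | starting material
16 | (3-methylbuta-1,2-dien-1-yl)lithium | [Li]C=C=C(C)C | intermediate (not isolated)
17 | 1,3-dimethyl-2-(3-methylbuta-1,2-dien-1-yl)-7,8-bis(triethylsilyloxy)bicyclo[2.2.2]oct-5-en-2-ol; allene over the C7=C8 alkene, carbinol hydroxyl toward the silyloxy bridge | C[C@H]1[C@@](O)(C=C=C(C)C)[C@@]2(C)C=C[C@@H]1[C@@H](O[Si](CC)(CC)CC)[C@H]2O[Si](CC)(CC)CC | intermediate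
18 | potassium alkoxide of 17 | C[C@H]1[C@@]([O-])(C=C=C(C)C)[C@@]2(C)C=C[C@@H]1[C@@H](O[Si](CC)(CC)CC)[C@H]2O[Si](CC)(CC)CC.[K+] | intermediate (not isolated)
19 | potassium dienolate (C4–O, C4=C5, C6=CMe2) of 20 | CC[Si](CC)(CC)O[C@@H]1[C@@H]2[C@@H](C)C([O-])=CC(=C(C)C)[C@@H]2C=C(C)[C@@H]1O[Si](CC)(CC)CC.[K+] | intermediate (not isolated)
20 | (1R,2S,3R,7R,10S)-3,9-dimethyl-6-(propan-2-ylidene)-1,10-bis(triethylsilyloxy)-cis-decal-8-en-4-one (route numbering) | CC[Si](CC)(CC)O[C@@H]1[C@@H]2[C@@H](C)C(=O)CC(=C(C)C)[C@@H]2C=C(C)[C@@H]1O[Si](CC)(CC)CC | intermediate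
21 | (1R,2S,3R,7R,10S)-1,10-dihydroxy-3,9-dimethyl-6-(propan-2-ylidene)-cis-decal-8-en-4-one (route numbering) | O[C@@H]1[C@@H]2[C@@H](C)C(=O)CC(=C(C)C)[C@@H]2C=C(C)[C@@H]1O | intermediate
22 | (1R,2S,3R,7R,10S)-1,10-diacetoxy-3,9-dimethyl-6-(propan-2-ylidene)-cis-decal-8-en-4-one (route numbering) | CC(=O)O[C@@H]1[C@@H]2[C@@H](C)C(=O)CC(=C(C)C)[C@@H]2C=C(C)[C@@H]1OC(C)=O | intermediate
23 | potassium dienolate of 22 | CC(=O)O[C@@H]1[C@@H]2[C@@H](C)C([O-])=CC(=C(C)C)[C@@H]2C=C(C)[C@@H]1OC(C)=O.[K+] | intermediate (not isolated)
24 | 1,10-diacetoxy-5-hydroxy-3,9-dimethyl-6-(propan-2-ylidene)-cis-decal-8-en-4-one, C5 epimers | CC(=O)O[C@@H]1[C@@H]2[C@@H](C)C(=O)C(O)C(=C(C)C)[C@@H]2C=C(C)[C@@H]1OC(C)=O | intermediate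
25 | 4,5-enediol of 24 | CC(=O)O[C@@H]1[C@@H]2[C@@H](C)C(O)=C(O)C(=C(C)C)[C@@H]2C=C(C)[C@@H]1OC(C)=O | intermediate (not isolated)
26 | CNP0333818.1: (1R,2S,3R,4S,7R,10S)-1,10-diacetoxy-4-hydroxy-3,9-dimethyl-6-(propan-2-ylidene)-cis-decal-8-en-5-one (route numbering) | CC(=O)O[C@@H]1[C@@H]2[C@@H](C)[C@H](O)C(=O)C(=C(C)C)[C@@H]2C=C(C)[C@@H]1OC(C)=O | target

**Count**

Total step count: 13. Longest linear sequence: 13 steps (1 to 26); 4 and 15 enter as commercial reagents.

**Steps most likely to fail**

Step 5. The osmylation may escape the hydrogen-bond control and take place on the open side that both etheno bridges share, which would lose both the choice of alkene and the choice of face. The fallback sets out from 3 and comes back at 14, and lets shape decide by oxygenating ring A before the second alkene exists. Racemic 3 is resolved on the same chiral phase, now keeping the antipode (6R)-6-acetoxy-2,6-dimethylcyclohexa-2,4-dien-1-one F1, because the oxygenated bridge then comes from the diene. Diels–Alder reaction with maleic anhydride (PhMe, 80 °C), endo and on the acetoxy-bearing face of the dienone, should give the anhydride adduct F2; any adduct formed on the other face is a diastereomer and is removed here. OsO4 (cat.) with N-methylmorpholine N-oxide in aqueous acetone can reach the only alkene solely from the side of the ketone bridge, since the other face lies under the endo dicarboxy bridge, and should deliver, with opening of the anhydride, the diol diacid F3. Et3SiOTf and 2,6-lutidine followed by a mild aqueous work-up would give the bis(silyl ether) diacid F4. Oxidative bis-decarboxylation with Pb(OAc)4 and pyridine then creates the C7=C8 alkene in the acetoxy ketone F5. SmI2 followed by NaOMe, as in step 7, removes the acetoxy group and settles the C3 methyl, which leads to 14.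

Step 9. The alkoxide may be diverted before it rearranges, by transfer of the C10 silyl group to the C4 oxygen or by fragmentation, and the shift itself may be slow because one allene methyl points into the forming C6–C7 bond. The fallback sets out from 17 and comes back at 20, and replaces the charged rearrangement by a neutral one. Silylation of the tertiary hydroxyl with N-(trimethylsilyl)imidazole would give the trimethylsilyl ether F6. Heating in o-dichlorobenzene (180–200 °C, sealed tube) should bring about the thermal siloxy-Cope rearrangement to the trimethylsilyl dienol ether F7. Aqueous citric acid in THF at 0 °C would then hydrolyse it with protonation at C5 to 20.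

Step 13. The base-mediated tautomerisation may stop short, or run past the conjugated ketol to the diosphenol tautomer by protonation at the isopropylidene carbon. The fallback sets out from 24 and comes back at 26, and replaces the tautomerisation by a reduction and a selective oxidation. NaBH4 with CeCl3·7H2O in MeOH at −78 °C should reduce the C4 ketone by axial hydride delivery to the 4,5-diol diacetate F8. MnO2 in CH2Cl2 would then oxidise only the allylic C5 hydroxyl, which gives 26 directly.

**Further compounds**

F1 | step 5 | (6R)-6-acetoxy-2,6-dimethylcyclohexa-2,4-dien-1-one | CC(=O)O[C@]1(C)C=CC=C(C)C1=O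
F2 | step 5 | endo maleic anhydride adduct of F1 (anhydride bridge on the acetoxy side, under the C1=C10 alkene) | CC(=O)O[C@@]1(C)C(=O)[C@]2(C)C=C[C@H]1[C@H]3C(=O)OC(=O)[C@@H]23
F3 | step 5 | diol diacid: 3-acetoxy-7,8-dihydroxy-1,3-dimethyl-2-oxobicyclo[2.2.2]octane-5,6-dicarboxylic acid, hydroxyls toward the ketone bridge | CC(=O)O[C@@]1(C)C(=O)[C@]2(C)[C@H](O)[C@H](O)[C@H]1[C@@H](C(=O)O)[C@H]2C(=O)O
F4 | step 5 | bis(triethylsilyl ether) of F3 | CC(=O)O[C@@]1(C)C(=O)[C@]2(C)[C@H](O[Si](CC)(CC)CC)[C@H](O[Si](CC)(CC)CC)[C@H]1[C@@H](C(=O)O)[C@H]2C(=O)O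
F5 | step 5 | 3-acetoxy-1,3-dimethyl-7,8-bis(triethylsilyloxy)bicyclo[2.2.2]oct-5-en-2-one, acetoxy group toward the C7=C8 alkene | CC(=O)O[C@@]1(C)C(=O)[C@]2(C)[C@H](O[Si](CC)(CC)CC)[C@H](O[Si](CC)(CC)CC)[C@H]1C=C2
F6 | step 9 | trimethylsilyl ether of 17 at the C4 oxygen | C[C@H]1[C@@](O[Si](C)(C)C)(C=C=C(C)C)[C@@]2(C)C=C[C@@H]1[C@@H](O[Si](CC)(CC)CC)[C@H]2O[Si](CC)(CC)CC
F7 | step 9 | trimethylsilyl dienol ether of 20 (C4–OSiMe3, C4=C5, C6=CMe2) | CC[Si](CC)(CC)O[C@@H]1[C@@H]2[C@@H](C)C(O[Si](C)(C)C)=CC(=C(C)C)[C@@H]2C=C(C)[C@@H]1O[Si](CC)(CC)CC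
F8 | step 13 | 1,10-diacetoxy-4,5-dihydroxy-3,9-dimethyl-6-(propan-2-ylidene)-cis-decal-8-ene, C4 as in the target, C5 epimers | CC(=O)O[C@@H]1[C@@H]2[C@@H](C)[C@H](O)C(O)C(=C(C)C)[C@@H]2C=C(C)[C@@H]1OC(C)=O
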